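The three arylglycerol ether arms are removed to leave a differentially protected (7R,7′R,8S,8′S)-syringaresinol, and its furofuran is cut through ring 2 (C7, O, C9′, C8′, C8): the three-atom unit C7–O–C9′ is a carbonyl ylide, and C8–C8′ is the alkene of an (R)-γ-aryl butenolide, the later ring 1 (C7′, O, C9, C8, C8′). One intermolecular [3+2] cycloaddition thus forms C7–C8 and C9′–C8′, closes ring 2 and sets C7, C8 and C8′ from the single centre C7′. Its precursors are (R)-5-(4-benzyloxy-3,5-dimethoxyphenyl)furan-2(5H)-one and the racemic chloromethyl ether of (4-allyloxy-3,5-dimethoxyphenyl)(dimethylphenylsilyl)methanol. The arms are then grown by auxiliary-controlled glycolate aldol reactions.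

Key step: step 7

Conventions and remarks on the chemistry
- Lignan numbering is used. SR = (7R,7′R,8S,8′S)-syringaresinol. O-4 is the phenolic oxygen of the aryl group on C7 (ylide half), O-4′ that of the aryl group on C7′ (butenolide half). G1, G2, G3 are the guaiacylglycerol units (own C7, C8, C9): G1 on O-4, G2 on O-4′, G3 on O-4 of G2. Xc(S), Xc(R) = (S)- or (R)-4-benzyl-2-oxooxazolidin-3-yl. SR is C2-symmetric, so it does not matter which half carries which arm.
- The (R) configuration of the butenolide was checked against C7′ of the target and is the one needed. The same spatial arrangement is named (S) in ynoate 5, because alkynyl outranks aryl.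
- Design changes to the cycloaddition partners: benzyl sits on the butenolide aryl and allyl on the ylide aryl, so that no allyl ether meets the alkyne semihydrogenation. Silicon carries Me2Ph, so that the α-silyl carbinol is made in one catalytic step and silicon is more fluorophilic.
- The boron aldol of an aryloxyacetyl imide gives the 2,3-syn adduct, which is the threo arylglycerol. The erythro units of the target therefore need inversion at C7; this is done once, for all three units, in step 28.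
- Assumption: (R,R)-ProPhenol delivers the alkynyl group to the Re face of 3. The sense is to be confirmed on 7, and the (S,S)-ligand is used if it proves opposite.

Step 1
Reactants: 1 syringaldehyde; 2 benzyl bromide
Product: 3 4-(benzyloxy)-3,5-dimethoxybenzaldehyde
Conditions: K2CO3, DMF, 60 °C
Reagents that add atoms: none
Why: Williamson O-alkylation of the acidic phenol by a reactive benzylic bromide; the benzyl ether withstands organozinc addition, poisoned-palladium hydrogenation, fluoride and hydride.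

Step 2
Reactants: 3 4-(benzyloxy)-3,5-dimethoxybenzaldehyde; 4 methyl propiolate
Product: 5 methyl (S)-4-[4-(benzyloxy)-3,5-dimethoxyphenyl]-4-hydroxybut-2-ynoate
Conditions: Me2Zn (3 equiv), (R,R)-ProPhenol [2,6-bis{[(R)-2-(hydroxydiphenylmethyl)pyrrolidin-1-yl]methyl}-4-methylphenol] (20 mol %), Ph3P=O (40 mol %), toluene, 4 °C; aq. NH4Cl
Reagents that add atoms: none
Why: Catalytic enantioselective alkynylation (dinuclear zinc ProPhenol catalysis) of a non-enolisable aryl aldehyde by the zinc acetylide of methyl propiolate, in which Re-face delivery sets the carbinol centre (the later C7′).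

Step 3
Reactants: 5 methyl (S)-4-[4-(benzyloxy)-3,5-dimethoxyphenyl]-4-hydroxybut-2-ynoate
Product: 7 (R)-5-[4-(benzyloxy)-3,5-dimethoxyphenyl]furan-2(5H)-one, via Z-hydroxy enoate 6 (not isolated)
Conditions: H2 (1 atm), Pd/CaCO3 poisoned with Pb(OAc)2, quinoline, EtOAc, rt; then PPTS (5 mol %), CH2Cl2, rt
Reagents that add atoms: none
Why: Lindlar cis-semihydrogenation gives the Z-enoate, whose hydroxyl and ester are held cis and lactonise under mild acid; the carbinol centre is not touched and the benzyl ether survives the poisoned catalyst.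

Step 4
Reactants: 1 syringaldehyde; 8 allyl bromide
Product: 9 4-(allyloxy)-3,5-dimethoxybenzaldehyde
Conditions: K2CO3, DMF, 50 °C
Reagents that add atoms: none
Why: Williamson O-alkylation; the allyl ether is inert to silyl-copper addition, chloromethylation, fluoride and hydride, and is later removed under neutral palladium catalysis.

Step 5
Reactants: 9 4-(allyloxy)-3,5-dimethoxybenzaldehyde; 10 (dimethylphenylsilyl)boronic acid pinacol ester
Product: 12 rac-[4-(allyloxy)-3,5-dimethoxyphenyl](dimethylphenylsilyl)methanol, via O-boryl ether 11 (not isolated)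
Conditions: (IPr)CuCl [IPr = 1,3-bis(2,6-diisopropylphenyl)imidazol-2-ylidene] (5 mol %), NaOtBu (10 mol %), THF, 0 °C → rt; aq. NH4Cl
Reagents that add atoms: none
Why: Copper-catalysed 1,2-addition of a silyl nucleophile from a silylborane to an aldehyde, which traps the oxygen as a boryl ether, so that no free α-silyl alkoxide forms and Brook rearrangement is avoided; the new centre is racemic and becomes the planar ylide carbon in step 7.

Step 6
Reactants: 12 rac-[4-(allyloxy)-3,5-dimethoxyphenyl](dimethylphenylsilyl)methanol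
Product: 13 rac-chloromethyl [4-(allyloxy)-3,5-dimethoxyphenyl](dimethylphenylsilyl)methyl ether
Conditions: (CH2O)n (1.5 equiv), Me3SiCl (3 equiv), CH2Cl2, 0 °C → rt; volatiles removed, used crude
Reagents that add atoms: formaldehyde (as paraformaldehyde), C=O; chlorotrimethylsilane, C[Si](C)(C)Cl
Why: Chloromethylation of an alcohol (hemiformal, oxocarbenium ion, chloride capture) under anhydrous, weakly acidic conditions that leave the C–Si bond and the allyl ether in place.

Step 7
Reactants: 7 (R)-5-[4-(benzyloxy)-3,5-dimethoxyphenyl]furan-2(5H)-one; 13 rac-chloromethyl [4-(allyloxy)-3,5-dimethoxyphenyl](dimethylphenylsilyl)methyl ether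
Product: 15 (1R,2R,5S,6R)-2-[4-(allyloxy)-3,5-dimethoxyphenyl]-6-[4-(benzyloxy)-3,5-dimethoxyphenyl]-3,7-dioxabicyclo[3.3.0]octan-8-one (exo,exo), via carbonyl ylide 14 (not isolated)
Conditions: CsF (dried, 4 equiv), MeCN, rt; 13 (2 equiv) added over 2 h to 7 and CsF
Reagents that add atoms: none
Why: Fluoride attacks silicon and chloride leaves in a 1,3-elimination that gives the non-stabilised carbonyl ylide 14, which adds across the electron-poor C8=C8′ bond of 7 in a concerted, suprafacial 1,3-dipolar [3+2] cycloaddition; the closest known reaction type is the cycloaddition of fluoride-generated carbonyl ylides from α-silyl chloromethyl ethers with acrylates, maleates and enones. Ring 2 (C7, O, C9′, C8′, C8) is closed by the cycloaddition itself, C7–C8 and C9′–C8′ forming in one step, and the cis ring fusion follows from the ring-locked Z alkene. C8′ is set by approach anti to the C7′ aryl group (the only stereocentre of 7), C8 is tied to C8′ by the suprafacial addition, and C7 is set by the exo transition state that keeps the ylide aryl group away from the lactone ring. The step needs the CH2 terminus at the β-carbon C8′ and the benzylic terminus at C8; this is secured by the larger HOMO coefficient at the unsubstituted ylide carbon meeting the larger LUMO coefficient at the β-carbon, and by the bulky benzylic terminus avoiding the carbon next to the C7′ aryl group. Racemisation of 7 through γ-deprotonation should be held back by the low solubility of CsF in MeCN, the slow addition of 13 and the fluorophilic PhMe2Si group, which takes up fluoride as it dissolves.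

Step 8
Reactants: 15 bicyclic lactone
Product: 16 (2R,3S,4S)-2-[4-(allyloxy)-3,5-dimethoxyphenyl]-4-{(R)-[4-(benzyloxy)-3,5-dimethoxyphenyl](hydroxy)methyl}-3-(hydroxymethyl)tetrahydrofuran
Conditions: LiAlH4 (2 equiv), THF, 0 °C; NaOH/H2O work-up
Reagents that add atoms: none
Why: Hydride reduction of the lactone to the 1,4-diol, which leaves ring 2, the allyl and benzyl ethers and all four stereocentres untouched (C7′ keeps its oxygen).

Step 9
Reactants: 16 diol
Product: 18 4-O-allyl-4′-O-benzyl-SR, via primary mesylate 17 (not isolated)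
Conditions: MsCl (1.1 equiv), pyridine, 0 °C → rt
Reagents that add atoms: none
Why: Selective sulfonylation of the primary hydroxyl followed by intramolecular Williamson etherification (5-exo-tet) by the benzylic hydroxyl closes ring 1 with retention at C7′; any leakage through the benzylic cation converges on the same, thermodynamically preferred exo-aryl ether.

Step 10
Reactants: 18 4-O-allyl-4′-O-benzyl-SR
Product: 19 4′-O-benzyl-SR (free 4-OH)
Conditions: Pd(PPh3)4 (5 mol %), morpholine (5 equiv), THF, rt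
Reagents that add atoms: none
Why: Tsuji–Trost deallylation through a π-allylpalladium complex trapped by morpholine, under neutral conditions that spare the benzyl ether and the acid-sensitive furofuran.

Step 11
Reactants: 20 (S)-4-benzyl-2-oxazolidinone; 21 bromoacetyl bromide
Product: 22 (S)-4-benzyl-3-(bromoacetyl)oxazolidin-2-one
Conditions: n-BuLi (1.0 equiv), THF, −78 °C; then 21 (1.1 equiv), −78 °C
Reagents that add atoms: none
Why: N-acylation of the lithiated oxazolidinone at −78 °C, where the acyl bromide reacts much faster than the alkyl bromide.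

Step 12
Reactants: 19 4′-O-benzyl-SR; 22 (S)-4-benzyl-3-(bromoacetyl)oxazolidin-2-one
Product: 23 SR 4′-O-benzyl ether 4-O-[2-oxo-2-Xc(S)-ethyl] ether
Conditions: K2CO3 (2 equiv), KI (10 mol %), acetone, 40 °C
Reagents that add atoms: none
Why: Williamson O-alkylation of the 2,6-dimethoxyphenoxide at a primary carbon activated by the imide carbonyl (SN2), the mild carbonate base leaving the imide and the furofuran intact.

Step 13
Reactants: 24 vanillin
Product: 25 3-methoxy-4-(triisopropylsilyloxy)benzaldehyde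
Conditions: i-Pr3SiCl, imidazole, DMF, rt
Reagents that add atoms: chlorotriisopropylsilane, CC(C)[Si](Cl)(C(C)C)C(C)C
Why: Phenol silylation; the aryl triisopropylsilyl ether withstands boron aldol, borohydride, carbonate, hydrogenolysis and Mitsunobu conditions and is removed by fluoride at the end.

Step 14
Reactants: 23 SR 4′-O-benzyl ether 4-O-[2-oxo-2-Xc(S)-ethyl] ether; 25 3-methoxy-4-(triisopropylsilyloxy)benzaldehyde
Product: 27 SR 4′-O-benzyl ether 4-O-{(2S,3R)-3-hydroxy-3-[3-methoxy-4-(triisopropylsilyloxy)phenyl]-1-oxo-1-Xc(S)-propan-2-yl} ether, via Z dibutylboron enolate 26 (not isolated)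
Conditions: i-Pr2NEt (1.5 equiv) then n-Bu2BOTf (1.3 equiv), CH2Cl2, −78 → 0 °C; 25 (1.3 equiv), −78 → 0 °C; then pH 7 buffer, MeOH, 30% H2O2, 0 °C
Reagents that add atoms: none
Why: Evans boron aldol, in which the Z(O) enolate reacts through a Zimmerman–Traxler chair on the face away from the benzyl group of the auxiliary and so sets C8 and C7 of G1 (2,3-syn, threo); the amine is present before the boron triflate so that the furofuran does not meet free Lewis acid.

Step 15
Reactants: 27 aldol adduct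
Product: 28 SR 4′-O-benzyl ether 4-O-[(7R,8R)-threo-4-O-TIPS-guaiacylglycerol-8-yl] ether
Conditions: LiBH4 (2 equiv), MeOH (2 equiv), THF, 0 °C
Reagents that add atoms: none
Why: Reductive cleavage of the N-acyloxazolidinone to the primary alcohol C9 with return of the auxiliary; no stereocentre is involved.

Step 16
Reactants: 28 benzyl ether with G1 diol
Product: 29 SR 4-O-[(7R,8R)-threo-4-O-TIPS-guaiacylglycerol-8-yl] ether (free 4′-OH)
Conditions: H2 (1 atm), 10% Pd/C, NaHCO3 (solid), EtOAc, rt, stopped at full conversion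
Reagents that add atoms: none
Why: Hydrogenolysis of the aryl benzyl ether, which in neutral ethyl acetate is much faster than cleavage of the furofuran C–O bonds or of the free secondary benzylic alcohol; silyl ethers are inert.

Step 17
Reactants: 29 phenol with G1 diol; 22 (S)-4-benzyl-3-(bromoacetyl)oxazolidin-2-one
Product: 30 SR 4-O-[(7R,8R)-threo-4-O-TIPS-guaiacylglycerol-8-yl] 4′-O-[2-oxo-2-Xc(S)-ethyl] diether
Conditions: K2CO3 (2 equiv), KI (10 mol %), acetone, 40 °C
Reagents that add atoms: none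
Why: Williamson O-alkylation as in step 12; only the phenol is acidic enough for carbonate, so the two alcohols of G1 stay free.

Step 18
Reactants: 30 imide with G1 diol
Product: 31 SR 4-O-[(7R,8R)-7,9-di-O-acetyl-4-O-TIPS-guaiacylglycerol-8-yl] 4′-O-[2-oxo-2-Xc(S)-ethyl] diether
Conditions: Ac2O (4 equiv), pyridine, DMAP (5 mol %), CH2Cl2, 0 °C → rt
Reagents that add atoms: acetic anhydride, CC(=O)OC(C)=O
Why: Acetylation parks the two hydroxyls of G1 so that they cannot quench the boron enolate of step 25; the esters are removed without an extra step by the borohydride of step 26.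

Step 19
Reactants: 32 (R)-4-benzyl-2-oxazolidinone; 21 bromoacetyl bromide
Product: 33 (R)-4-benzyl-3-(bromoacetyl)oxazolidin-2-one
Conditions: n-BuLi (1.0 equiv), THF, −78 °C; then 21 (1.1 equiv), −78 °C
Reagents that add atoms: none
Why: N-acylation as in step 11, with the antipodal auxiliary needed for the (7R,8S) unit G3.

Step 20
Reactants: 34 (E)-isoeugenol; 33 (R)-4-benzyl-3-(bromoacetyl)oxazolidin-2-one
Product: 35 (R)-4-benzyl-3-{2-[2-methoxy-4-((E)-prop-1-enyl)phenoxy]acetyl}oxazolidin-2-one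
Conditions: K2CO3 (2 equiv), KI (10 mol %), acetone, 40 °C
Reagents that add atoms: none
Why: Williamson O-alkylation of an unhindered guaiacyl phenol; the propenyl group is a masked formyl group that is inert to the enolisation, which a free aldehyde would not be.

Step 21
Reactants: 35 aryloxyacetyl imide; 25 3-methoxy-4-(triisopropylsilyloxy)benzaldehyde
Product: 37 (R)-4-benzyl-3-{(2R,3S)-3-hydroxy-3-[3-methoxy-4-(triisopropylsilyloxy)phenyl]-2-[2-methoxy-4-((E)-prop-1-enyl)phenoxy]propanoyl}oxazolidin-2-one, via Z dibutylboron enolate 36 (not isolated)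
Conditions: i-Pr2NEt (1.5 equiv) then n-Bu2BOTf (1.3 equiv), CH2Cl2, −78 → 0 °C; 25 (1.2 equiv), −78 → 0 °C; then pH 7 buffer, MeOH, 30% H2O2, 0 °C
Reagents that add atoms: none
Why: Evans boron aldol as in step 14 with the (R)-auxiliary, which sets C8 and C7 of G3 in the mirror-image syn (threo) sense.

Step 22
Reactants: 37 aldol adduct
Product: 38 (1S,2S)-1-[3-methoxy-4-(triisopropylsilyloxy)phenyl]-2-[2-methoxy-4-((E)-prop-1-enyl)phenoxy]propane-1,3-diol
Conditions: LiBH4 (2 equiv), MeOH (2 equiv), THF, 0 °C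
Reagents that add atoms: none
Why: Reductive cleavage of the N-acyloxazolidinone to the threo 1,3-diol with return of the auxiliary; the alkene and the silyl ether are inert.

Step 23
Reactants: 38 threo diol
Product: 39 (1S,2S)-1-[3-methoxy-4-(triisopropylsilyloxy)phenyl]-2-[2-methoxy-4-((E)-prop-1-enyl)phenoxy]propane-1,3-diyl diacetate
Conditions: Ac2O (4 equiv), pyridine, DMAP (5 mol %), CH2Cl2, 0 °C → rt
Reagents that add atoms: acetic anhydride, CC(=O)OC(C)=O
Why: Acetylation of both hydroxyls gives an aldehyde partner without acidic protons for step 25; the esters fall in step 26.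

Step 24
Reactants: 39 diacetate
Product: 41 (1S,2S)-2-(4-formyl-2-methoxyphenoxy)-1-[3-methoxy-4-(triisopropylsilyloxy)phenyl]propane-1,3-diyl diacetate, via glycol 40 (not isolated)
Conditions: OsO4 (2 mol %), NaIO4 (4 equiv), 2,6-lutidine (2 equiv), dioxane/H2O 3:1, rt
Reagents that add atoms: osmium tetroxide, O=[Os](=O)(=O)=O (oxygen of the new formyl group; reoxidised by sodium periodate, [Na+].[O-]I(=O)(=O)=O)
Why: Lemieux–Johnson oxidative cleavage (catalytic dihydroxylation of the electron-rich styrene-type alkene, then periodate cleavage of the glycol) unmasks the aldehyde; esters, the silyl ether and the alkoxyarenes are inert.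

Step 25
Reactants: 31 imide with G1 diacetate; 41 aldehyde carrying G3
Product: 43 SR 4-O-[(7R,8R)-7,9-di-O-acetyl-4-O-TIPS-guaiacylglycerol-8-yl] 4′-O-{(2S,3R)-3-hydroxy-1-oxo-1-Xc(S)-3-aryl-propan-2-yl} diether in which aryl is the 3-methoxyphenyl ring of G2 carrying at O-4 the (7S,8S)-7,9-di-O-acetyl-4-O-TIPS-guaiacylglycerol-8-yl unit G3, via Z dibutylboron enolate 42 (not isolated)
Conditions: i-Pr2NEt (1.8 equiv) then n-Bu2BOTf (1.5 equiv), CH2Cl2, −78 → 0 °C; 41 (1.2 equiv), −78 → 0 °C; then pH 7 buffer, MeOH, 30% H2O2, 0 °C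
Reagents that add atoms: none
Why: Evans boron aldol used as the fragment coupling, the (S)-auxiliary alone fixing C8 and C7 of G2 (syn, threo) whatever the remote stereocentres; acetates, silyl ethers and the furofuran tolerate the amine-buffered boron triflate.

Step 26
Reactants: 43 aldol adduct
Product: 44 tris-threo hexaol: SR 4-O-[(7R,8R)-4-O-TIPS-guaiacylglycerol-8-yl] 4′-O-{(7R,8R)-4-O-[(7S,8S)-4-O-TIPS-guaiacylglycerol-8-yl]guaiacylglycerol-8-yl} diether
Conditions: LiBH4 (10 equiv), MeOH (10 equiv), THF, 0 °C → rt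
Reagents that add atoms: none
Why: One borohydride reduction cleaves the N-acyloxazolidinone to the primary alcohol and reduces off the four acetates, so that all three units stand as free threo 1,3-diols; aryl silyl ethers are inert.

Step 27
Reactants: 44 hexaol
Product: 45 tris(9-O-tert-butyldimethylsilyl) ether of 44 (three free C7 hydroxyls)
Conditions: t-BuMe2SiCl (3.3 equiv), imidazole, CH2Cl2/DMF, 0 °C
Reagents that add atoms: tert-butyldimethylsilyl chloride, CC(C)(C)[Si](C)(C)Cl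
Why: Selective silylation, the three primary hydroxyls reacting far faster than the hindered secondary benzylic ones.

Step 28
Reactants: 45 tris-silyl ether
Product: 46 tris-erythro tris(7-O-4-nitrobenzoate): G1 (7S,8R) G2 (7S,8R) G3 (7R,8S) with three 9-O-TBS and two aryl O-TIPS groups
Conditions: 4-nitrobenzoic acid (6 equiv), PPh3 (6 equiv), DIAD (6 equiv), THF, 0 °C → rt
Reagents that add atoms: 4-nitrobenzoic acid, OC(=O)c1ccc(cc1)[N+](=O)[O-]
Why: Mitsunobu inversion, each secondary benzylic hydroxyl being activated as an alkoxyphosphonium ion and displaced by 4-nitrobenzoate with inversion (SN2), which turns the three threo units into the erythro units of the target; the acidic nucleophile and the silylated primary hydroxyls work against ionisation and neighbouring-group participation.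

Step 29
Reactants: 46 tris(4-nitrobenzoate)
Product: 47 tris-erythro triol with three 9-O-TBS and two aryl O-TIPS groups
Conditions: K2CO3 (0.5 equiv), MeOH/THF 1:1, 0 °C
Reagents that add atoms: none
Why: Base-catalysed methanolysis (transesterification) of the activated esters at 0 °C, done while the phenols are still silylated so that no phenoxide faces a benzylic leaving group and no quinone methide can form.

Step 30
Reactants: 47 silylated triol
Product: 48 target CNP0316493.2
Conditions: Bu4NF (8 equiv), AcOH (8 equiv), THF, rt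
Reagents that add atoms: none
Why: Fluoride-induced cleavage of the three alkyl TBS and two aryl TIPS ethers, buffered by acetic acid so that the free p-hydroxybenzyl alcohols and the furofuran do not meet strong base.

Compound list
1 | syringaldehyde | COc1cc(C=O)cc(OC)c1O | starting material
2 | benzyl bromide | BrCc1ccccc1 | starting material
3 | 4-(benzyloxy)-3,5-dimethoxybenzaldehyde | COc1cc(C=O)cc(OC)c1OCc1ccccc1 | intermediate
4 | methyl propiolate | C#CC(=O)OC | starting material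
5 | methyl (S)-4-[4-(benzyloxy)-3,5-dimethoxyphenyl]-4-hydroxybut-2-ynoate | COC(=O)C#C[C@@H](O)c1cc(OC)c(OCc2ccccc2)c(OC)c1 | intermediate
6 | methyl (R,Z)-4-[4-(benzyloxy)-3,5-dimethoxyphenyl]-4-hydroxybut-2-enoate | COC(=O)/C=C\[C@@H](O)c1cc(OC)c(OCc2ccccc2)c(OC)c1 | intermediate (not isolated)
7 | (R)-5-[4-(benzyloxy)-3,5-dimethoxyphenyl]furan-2(5H)-one | COc1cc([C@H]2C=CC(=O)O2)cc(OC)c1OCc1ccccc1 | intermediate
8 | allyl bromide | C=CCBr | starting material
9 | 4-(allyloxy)-3,5-dimethoxybenzaldehyde | C=CCOc1c(OC)cc(C=O)cc1OC | intermediate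
10 | (dimethylphenylsilyl)boronic acid pinacol ester | C[Si](C)(c1ccccc1)B1OC(C)(C)C(C)(C)O1 | starting material
11 | rac-O-(pinacolboryl) ether of 12 | C=CCOc1c(OC)cc(C(OB2OC(C)(C)C(C)(C)O2)[Si](C)(C)c2ccccc2)cc1OC | intermediate (not isolated)
12 | rac-[4-(allyloxy)-3,5-dimethoxyphenyl](dimethylphenylsilyl)methanol | C=CCOc1c(OC)cc(C(O)[Si](C)(C)c2ccccc2)cc1OC | intermediate
13 | rac-chloromethyl [4-(allyloxy)-3,5-dimethoxyphenyl](dimethylphenylsilyl)methyl ether | C=CCOc1c(OC)cc(C(OCCl)[Si](C)(C)c2ccccc2)cc1OC | intermediate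
14 | carbonyl ylide, 4-allyloxy-3,5-dimethoxyphenyl-CH=O(+)-CH2(−) | C=CCOc1c(OC)cc(C=[O+][CH2-])cc1OC | intermediate (not isolated)
15 | (1R,2R,5S,6R)-2-[4-(allyloxy)-3,5-dimethoxyphenyl]-6-[4-(benzyloxy)-3,5-dimethoxyphenyl]-3,7-dioxabicyclo[3.3.0]octan-8-one | COc1cc([C@@H]2OC[C@@H]3[C@H]2C(=O)O[C@H]3c2cc(OC)c(OCc4ccccc4)c(OC)c2)cc(OC)c1OCC=C | intermediate
16 | (2R,3S,4S)-2-[4-(allyloxy)-3,5-dimethoxyphenyl]-4-{(R)-[4-(benzyloxy)-3,5-dimethoxyphenyl](hydroxy)methyl}-3-(hydroxymethyl)tetrahydrofuran | COc1cc([C@@H]2OC[C@H]([C@H]2CO)[C@@H](O)c2cc(OC)c(OCc3ccccc3)c(OC)c2)cc(OC)c1OCC=C | intermediate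
17 | primary methanesulfonate of 16 | COc1cc([C@@H]2OC[C@H]([C@H]2COS(C)(=O)=O)[C@@H](O)c2cc(OC)c(OCc3ccccc3)c(OC)c2)cc(OC)c1OCC=C | intermediate (not isolated)
18 | 4-O-allyl-4′-O-benzyl-(7R,7′R,8S,8′S)-syringaresinol | COc1cc([C@@H]2OC[C@@H]3[C@H]2CO[C@H]3c2cc(OC)c(OCc4ccccc4)c(OC)c2)cc(OC)c1OCC=C | intermediate
19 | 4′-O-benzyl-(7R,7′R,8S,8′S)-syringaresinol | COc1cc([C@@H]2OC[C@@H]3[C@H]2CO[C@H]3c2cc(OC)c(OCc4ccccc4)c(OC)c2)cc(OC)c1O | intermediate
20 | (S)-4-benzyl-2-oxazolidinone | O=C1N[C@@H](Cc2ccccc2)CO1 | starting material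
21 | bromoacetyl bromide | BrCC(Br)=O | starting material
22 | (S)-4-benzyl-3-(bromoacetyl)oxazolidin-2-one | O=C(CBr)N1C(=O)OC[C@@H]1Cc1ccccc1 | intermediate
23 | SR 4′-O-benzyl ether 4-O-[2-oxo-2-Xc(S)-ethyl] ether | COc1cc([C@@H]2OC[C@@H]3[C@H]2CO[C@H]3c2cc(OC)c(OCc4ccccc4)c(OC)c2)cc(OC)c1OCC(=O)N1C(=O)OC[C@@H]1Cc1ccccc1 | intermediate
24 | vanillin | COc1cc(C=O)ccc1O | starting material
25 | 3-methoxy-4-(triisopropylsilyloxy)benzaldehyde | COc1cc(C=O)ccc1O[Si](C(C)C)(C(C)C)C(C)C | intermediate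
26 | Z(O) dibutylboron enolate of 23 | COc1cc([C@@H]2OC[C@@H]3[C@H]2CO[C@H]3c2cc(OC)c(OCc4ccccc4)c(OC)c2)cc(OC)c1O/C=C(\OB(CCCC)CCCC)N1C(=O)OC[C@@H]1Cc1ccccc1 | intermediate (not isolated)
27 | SR 4′-O-benzyl ether 4-O-{(2S,3R)-3-hydroxy-3-[3-methoxy-4-(triisopropylsilyloxy)phenyl]-1-oxo-1-Xc(S)-propan-2-yl} ether | COc1cc([C@@H]2OC[C@@H]3[C@H]2CO[C@H]3c2cc(OC)c(OCc4ccccc4)c(OC)c2)cc(OC)c1O[C@H](C(=O)N1C(=O)OC[C@@H]1Cc1ccccc1)[C@H](O)c1ccc(O[Si](C(C)C)(C(C)C)C(C)C)c(OC)c1 | intermediate
28 | SR 4′-O-benzyl ether 4-O-[(7R,8R)-threo-4-O-TIPS-guaiacylglycerol-8-yl] ether | COc1cc([C@@H]2OC[C@@H]3[C@H]2CO[C@H]3c2cc(OC)c(OCc4ccccc4)c(OC)c2)cc(OC)c1O[C@H](CO)[C@H](O)c1ccc(O[Si](C(C)C)(C(C)C)C(C)C)c(OC)c1 | intermediate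
29 | SR 4-O-[(7R,8R)-threo-4-O-TIPS-guaiacylglycerol-8-yl] ether, free 4′-OH | COc1cc([C@@H]2OC[C@@H]3[C@H]2CO[C@H]3c2cc(OC)c(O)c(OC)c2)cc(OC)c1O[C@H](CO)[C@H](O)c1ccc(O[Si](C(C)C)(C(C)C)C(C)C)c(OC)c1 | intermediate
30 | SR 4-O-[(7R,8R)-threo-4-O-TIPS-guaiacylglycerol-8-yl] 4′-O-[2-oxo-2-Xc(S)-ethyl] diether | COc1cc([C@@H]2OC[C@@H]3[C@H]2CO[C@H]3c2cc(OC)c(OCC(=O)N3C(=O)OC[C@@H]3Cc3ccccc3)c(OC)c2)cc(OC)c1O[C@H](CO)[C@H](O)c1ccc(O[Si](C(C)C)(C(C)C)C(C)C)c(OC)c1 | intermediate
31 | 30 with G1 as 7,9-di-O-acetate | COc1cc([C@@H]2OC[C@@H]3[C@H]2CO[C@H]3c2cc(OC)c(OCC(=O)N3C(=O)OC[C@@H]3Cc3ccccc3)c(OC)c2)cc(OC)c1O[C@H](COC(C)=O)[C@H](OC(C)=O)c1ccc(O[Si](C(C)C)(C(C)C)C(C)C)c(OC)c1 | intermediate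
32 | (R)-4-benzyl-2-oxazolidinone | O=C1N[C@H](Cc2ccccc2)CO1 | starting material
33 | (R)-4-benzyl-3-(bromoacetyl)oxazolidin-2-one | O=C(CBr)N1C(=O)OC[C@H]1Cc1ccccc1 | intermediate
34 | (E)-isoeugenol | COc1cc(/C=C/C)ccc1O | starting material
35 | (R)-4-benzyl-3-{2-[2-methoxy-4-((E)-prop-1-enyl)phenoxy]acetyl}oxazolidin-2-one | COc1cc(/C=C/C)ccc1OCC(=O)N1C(=O)OC[C@H]1Cc1ccccc1 | intermediate
36 | Z(O) dibutylboron enolate of 35 | COc1cc(/C=C/C)ccc1O/C=C(\OB(CCCC)CCCC)N1C(=O)OC[C@H]1Cc1ccccc1 | intermediate (not isolated)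
37 | (R)-4-benzyl-3-{(2R,3S)-3-hydroxy-3-[3-methoxy-4-(triisopropylsilyloxy)phenyl]-2-[2-methoxy-4-((E)-prop-1-enyl)phenoxy]propanoyl}oxazolidin-2-one | COc1cc(/C=C/C)ccc1O[C@@H](C(=O)N1C(=O)OC[C@H]1Cc1ccccc1)[C@@H](O)c1ccc(O[Si](C(C)C)(C(C)C)C(C)C)c(OC)c1 | intermediate
38 | (1S,2S)-1-[3-methoxy-4-(triisopropylsilyloxy)phenyl]-2-[2-methoxy-4-((E)-prop-1-enyl)phenoxy]propane-1,3-diol | COc1cc(/C=C/C)ccc1O[C@@H](CO)[C@@H](O)c1ccc(O[Si](C(C)C)(C(C)C)C(C)C)c(OC)c1 | intermediate
39 | diacetate of 38 | COc1cc(/C=C/C)ccc1O[C@@H](COC(C)=O)[C@@H](OC(C)=O)c1ccc(O[Si](C(C)C)(C(C)C)C(C)C)c(OC)c1 | intermediate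
40 | (1S,2S)-2-[4-(1,2-dihydroxypropyl)-2-methoxyphenoxy]-1-[3-methoxy-4-(triisopropylsilyloxy)phenyl]propane-1,3-diyl diacetate (glycol, diastereomer mixture) | COc1cc(C(O)C(C)O)ccc1O[C@@H](COC(C)=O)[C@@H](OC(C)=O)c1ccc(O[Si](C(C)C)(C(C)C)C(C)C)c(OC)c1 | intermediate (not isolated)
41 | (1S,2S)-2-(4-formyl-2-methoxyphenoxy)-1-[3-methoxy-4-(triisopropylsilyloxy)phenyl]propane-1,3-diyl diacetate | COc1cc(C=O)ccc1O[C@@H](COC(C)=O)[C@@H](OC(C)=O)c1ccc(O[Si](C(C)C)(C(C)C)C(C)C)c(OC)c1 | intermediate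
42 | Z(O) dibutylboron enolate of 31 | COc1cc([C@@H]2OC[C@@H]3[C@H]2CO[C@H]3c2cc(OC)c(O/C=C(\OB(CCCC)CCCC)N3C(=O)OC[C@@H]3Cc3ccccc3)c(OC)c2)cc(OC)c1O[C@H](COC(C)=O)[C@H](OC(C)=O)c1ccc(O[Si](C(C)C)(C(C)C)C(C)C)c(OC)c1 | intermediate (not isolated)
43 | aldol adduct: G1 (7R,8R) diacetate on O-4; on O-4′ the (2S,3R)-imide of G2, whose aryl carries G3 (7S,8S) diacetate | COc1cc([C@@H]2OC[C@@H]3[C@H]2CO[C@H]3c2cc(OC)c(O[C@H](C(=O)N3C(=O)OC[C@@H]3Cc3ccccc3)[C@H](O)c3ccc(O[C@@H](COC(C)=O)[C@@H](OC(C)=O)c4ccc(O[Si](C(C)C)(C(C)C)C(C)C)c(OC)c4)c(OC)c3)c(OC)c2)cc(OC)c1O[C@H](COC(C)=O)[C@H](OC(C)=O)c1ccc(O[Si](C(C)C)(C(C)C)C(C)C)c(OC)c1 | intermediate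
44 | tris-threo hexaol: G1 (7R,8R), G2 (7R,8R), G3 (7S,8S); aryl O-TIPS on G1 and G3 | COc1cc([C@@H]2OC[C@@H]3[C@H]2CO[C@H]3c2cc(OC)c(O[C@H](CO)[C@H](O)c3ccc(O[C@@H](CO)[C@@H](O)c4ccc(O[Si](C(C)C)(C(C)C)C(C)C)c(OC)c4)c(OC)c3)c(OC)c2)cc(OC)c1O[C@H](CO)[C@H](O)c1ccc(O[Si](C(C)C)(C(C)C)C(C)C)c(OC)c1 | intermediate
45 | tris(9-O-TBS) ether of 44 | COc1cc([C@@H]2OC[C@@H]3[C@H]2CO[C@H]3c2cc(OC)c(O[C@H](CO[Si](C)(C)C(C)(C)C)[C@H](O)c3ccc(O[C@@H](CO[Si](C)(C)C(C)(C)C)[C@@H](O)c4ccc(O[Si](C(C)C)(C(C)C)C(C)C)c(OC)c4)c(OC)c3)c(OC)c2)cc(OC)c1O[C@H](CO[Si](C)(C)C(C)(C)C)[C@H](O)c1ccc(O[Si](C(C)C)(C(C)C)C(C)C)c(OC)c1 | intermediate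
46 | tris-erythro tris(7-O-4-nitrobenzoate): G1 (7S,8R), G2 (7S,8R), G3 (7R,8S); three 9-O-TBS, two aryl O-TIPS | COc1cc([C@@H]2OC[C@@H]3[C@H]2CO[C@H]3c2cc(OC)c(O[C@H](CO[Si](C)(C)C(C)(C)C)[C@@H](OC(=O)c3ccc(cc3)[N+](=O)[O-])c3ccc(O[C@@H](CO[Si](C)(C)C(C)(C)C)[C@H](OC(=O)c4ccc(cc4)[N+](=O)[O-])c4ccc(O[Si](C(C)C)(C(C)C)C(C)C)c(OC)c4)c(OC)c3)c(OC)c2)cc(OC)c1O[C@H](CO[Si](C)(C)C(C)(C)C)[C@@H](OC(=O)c1ccc(cc1)[N+](=O)[O-])c1ccc(O[Si](C(C)C)(C(C)C)C(C)C)c(OC)c1 | intermediate
47 | tris-erythro triol: three 9-O-TBS, two aryl O-TIPS | COc1cc([C@@H]2OC[C@@H]3[C@H]2CO[C@H]3c2cc(OC)c(O[C@H](CO[Si](C)(C)C(C)(C)C)[C@@H](O)c3ccc(O[C@@H](CO[Si](C)(C)C(C)(C)C)[C@H](O)c4ccc(O[Si](C(C)C)(C(C)C)C(C)C)c(OC)c4)c(OC)c3)c(OC)c2)cc(OC)c1O[C@H](CO[Si](C)(C)C(C)(C)C)[C@@H](O)c1ccc(O[Si](C(C)C)(C(C)C)C(C)C)c(OC)c1 | intermediate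
48 | CNP0316493.2: SR 4-O-[(7S,8R)-erythro-guaiacylglycerol-8-yl] 4′-O-{(7S,8R)-erythro-4-O-[(7R,8S)-erythro-guaiacylglycerol-8-yl]guaiacylglycerol-8-yl} diether | COc1cc([C@@H](O)[C@H](CO)Oc2ccc([C@H](O)[C@@H](CO)Oc3c(OC)cc([C@@H]4OC[C@@H]5[C@H]4CO[C@H]5c4cc(OC)c(O[C@H](CO)[C@@H](O)c5ccc(O)c(OC)c5)c(OC)c4)cc3OC)cc2OC)ccc1O | target

Totals
Total steps: 30. Longest linear sequence: 19 steps (1, 2, 3, 7, 8, 9, 10, 12, 14, 15, 16, 17, 18, 25, 26, 27, 28, 29, 30; the branch through steps 4, 5, 6 is equally long).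

Steps most likely to fail

Step 7. What may go wrong: the ylide may add with the opposite orientation or to the face syn to the C7′ aryl group, or fluoride may deprotonate C7′ of the butenolide and erode its enantiopurity before the cycloaddition. The fallback sets out from 7 and 9 and comes back at 15; ring 2 is built stepwise instead of by cycloaddition. Benzophenone-sensitised irradiation of 7 in methanol (350 nm) adds the hydroxymethyl radical to C8′ anti to the aryl group and gives (4S,5R)-5-[4-(benzyloxy)-3,5-dimethoxyphenyl]-4-(hydroxymethyl)dihydrofuran-2(3H)-one F1. Its dianion (LDA, 2.2 equiv, THF, −78 °C) adds to aldehyde 9 anti to the hydroxymethyl group and gives (3R,4S,5R)-3-{[4-(allyloxy)-3,5-dimethoxyphenyl](hydroxy)methyl}-5-[4-(benzyloxy)-3,5-dimethoxyphenyl]-4-(hydroxymethyl)dihydrofuran-2(3H)-one F2 as both carbinol epimers. Camphorsulfonic acid (cat., CH2Cl2, 0 °C) ionises the electron-rich benzylic carbinol, and the primary hydroxyl closes ring 2 under thermodynamic control to the exo-aryl lactone 15.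

Step 28. What may go wrong: one of the three electron-rich benzylic oxyphosphonium ions may ionise, so that a site reacts with retention or eliminates and the product carries diastereomers that differ at a single C7. The fallback sets out from 45 and comes back at 47; the inversion is done by oxidation and reduction. Dess–Martin periodinane (NaHCO3, CH2Cl2, rt) oxidises the three carbinols to the tris(9-O-TBS) triketone F3. LiBH(s-Bu)3 (THF, −78 °C) then reduces each α-aryloxy ketone under Felkin–Anh control, hydride entering anti to the aryloxy group, which should give the erythro alcohols, that is triol 47.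

Step 6. What may go wrong: acid may break down the α-silyl benzylic carbinol (ionisation at the benzylic carbon, loss of silicon), or the symmetrical formal may form in place of the chloromethyl ether. The fallback sets out from 12 and comes back at 13. Me2S and dibenzoyl peroxide (MeCN, 0 °C) convert 12 under neutral conditions into rac-[4-(allyloxy)-3,5-dimethoxyphenyl](dimethylphenylsilyl)methyl methylthiomethyl ether F4. SO2Cl2 (CH2Cl2, −78 °C, cyclohexene as scavenger for the sulfenyl chloride) then exchanges the methylthio group for chloride to give 13.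

Further compounds
F1 | step 7 | (4S,5R)-5-[4-(benzyloxy)-3,5-dimethoxyphenyl]-4-(hydroxymethyl)dihydrofuran-2(3H)-one | OC[C@@H]1CC(=O)O[C@H]1c1cc(OC)c(OCc2ccccc2)c(OC)c1
F2 | step 7 | (3R,4S,5R)-3-{[4-(allyloxy)-3,5-dimethoxyphenyl](hydroxy)methyl}-5-[4-(benzyloxy)-3,5-dimethoxyphenyl]-4-(hydroxymethyl)dihydrofuran-2(3H)-one | OC[C@@H]1[C@H](C(O)c2cc(OC)c(OCC=C)c(OC)c2)C(=O)O[C@H]1c1cc(OC)c(OCc2ccccc2)c(OC)c1
F3 | step 28 | tris(9-O-TBS) triketone from 45 (C7 of G1, G2 and G3 as ketones) | COc1cc([C@@H]2OC[C@@H]3[C@H]2CO[C@H]3c2cc(OC)c(O[C@H](CO[Si](C)(C)C(C)(C)C)C(=O)c3ccc(O[C@@H](CO[Si](C)(C)C(C)(C)C)C(=O)c4ccc(O[Si](C(C)C)(C(C)C)C(C)C)c(OC)c4)c(OC)c3)c(OC)c2)cc(OC)c1O[C@H](CO[Si](C)(C)C(C)(C)C)C(=O)c1ccc(O[Si](C(C)C)(C(C)C)C(C)C)c(OC)c1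
F4 | step 6 | rac-[4-(allyloxy)-3,5-dimethoxyphenyl](dimethylphenylsilyl)methyl methylthiomethyl ether | C=CCOc1c(OC)cc(C(OCSC)[Si](C)(C)c2ccccc2)cc1OC
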